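(The readings are simulated for substances that don't exist, noise included.)

- If the left-handed substrate couples faster, the right-handed substrate builds an excess, so I followed that gain.

| flask | left-handed substrate | right-handed substrate | coupling partner | remark | time |
|---|---|---|---|---|---|
| Friday's | 47 mM | 47 mM | 160 mM | run made earlier |  |
| Wednesday's | 47 mM | 47 mM | 180 mM | run made earlier |  |
| zeta | 47 mM | 47 mM | 141 mM |  | 10 min |
| delta | 47 mM | 47 mM | 200 mM |  | 10 min |

- Friday's (time / min: right-handed substrate / %, left-handed substrate / %, left-handed product / %): 1.33: 29, 19, 22; 2.50: 16, 12, 29; 4.00: 17, 10, 33; 5.00: 9, 5, 34
- Wednesday's (time / min: right-handed substrate / %, left-handed substrate / %, left-handed product / %): 0.667: 33, 28, 18; 2.00: 17, 15, 31; 3.00: 14, 12, 34; 5.00: 11, 6, 40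

(readings scatter by 2 percentage points)

* which of the two ends with the higher excess of right-handed substrate over left-handed substrate among what is left of the two ("neither" if they lie within 2 percentage points) (zeta / delta / neither)
* excess of right-handed substrate over left-handed substrate among what is left of the two at the end, zeta
* excess of right-handed substrate over left-handed substrate among what is left of the two at the end, delta

- coupling partner is single-handed; left-handed substrate and right-handed substrate are mirror images of each other, charged as a racemate, each of them at the stated concentration
- an excess is the difference of the two amounts in percent of their sum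
- an excess is below zero if the other one leads
- the handed part of coupling partner does not stay in what it makes, so the products of the two hands are mirror images too

- I took the first reading of each run, divided ln(c(right-handed substrate)/c(left-handed substrate)) by time, by charged partner and by two, and averaged the runs.
- These readings gave 0.0140 L mol⁻¹ s⁻¹. I called it the lead, the gain in excess per unit of time and of c(coupling partner).
- Multiplied by c(coupling partner), it gave a pseudo-first-order starting gain of 0.118 min⁻¹ in zeta and 0.168 min⁻¹ in delta.
- Coupling slows this gain. I assumed one partner per substrate and equal products, so Friday's partner stood near 96.1 mM at 5.00 min, a factor of 0.601.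
- Friday's excess then read 28.6%. I took this as the crossing where gain meets wear, an assumed loss in proportion to the excess, which put the wear near 0.282 min⁻¹, a rough reading.
- With the substrate coupled, zeta would keep a factor of 0.333 and delta 0.530. Gain over wear gave me 14.0% for zeta and 31.5% for delta.
- The forecast said delta, with 17% and 34%, holding for zeta that “no partner is left to continue the resolution”. My zeta figure was lower than its value.
- The flasks gave 16.9% in zeta and 23.4% in delta, so delta ended higher. Zeta still held 47% of its coupling partner at 10.0 min.

    coupling partner + left-handed substrate → left-handed product (k = 0.0633 L mol⁻¹ s⁻¹)
    coupling partner + right-handed substrate → right-handed product (k = 0.0323 L mol⁻¹ s⁻¹)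
    left-handed product ⇌ right-handed product (k = 0.00187 s⁻¹)
    right-handed substrate ⇌ achiral form (K = 1.10, k = 0.00516 s⁻¹)
    left-handed substrate ⇌ achiral form (K = 1.10, k = 0.00516 s⁻¹)

- At 10.0 min in delta, the lead on the remaining partner gave a gain of 0.0973 min⁻¹, while achiral form, returning to both hands alike, gave a wear of 0.448 min⁻¹. Their quotient is 21.7%, beside the computed 23.4%.
- In a neighbour flask like delta but with 500 mM of partner, at 10.0 min, the same lead gives 0.341 min⁻¹ against a wear of 0.964 min⁻¹, a quotient of 35.4%. The computed excess there is 34.6%.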